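**Plan**

1. Retrosynthetic cuts, in order: (a) the C=C bond of the propenal on C5 (Wittig on a C5 formyl group); (b) the O1–C7a aryl ether bond of the dihydrofuran ring (intramolecular SNAr); (c) the C2–C3 bond (auxiliary-controlled syn aldol of a ring A arylacetyl imide with the ring B aldehyde); (d) the C3a–CH2 bond (C–H borylation and cross-coupling on methyl 4-fluoro-3-methoxybenzoate).
2. Enabling feature: in ring A the carbon that carries the propenal (C5) is para to C7a, the arene carbon bonded to O1, and C7a lies between C7–OMe and C3a. With C5 held as CO2Me and a fluoride on C7a, C7a becomes an SNAr site that the C2 oxygen reaches through a five-membered transition state.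
3. Forward order: ring A arylacetic acid; C2–C3 by aldol (chain and both stereocentres); auxiliary off to the carboxylate; closure of the dihydrofuran ring at O1–C7a; reduction, benzylic oxidation, two-carbon extension and final unmasking.
4. Stereochemistry: C2 and C3 both come from the boron aldol under (R)-4-benzyloxazolidin-2-one control (syn). The ring closure breaks no bond at C2 or C3, so syn maps onto 2,3-trans (2R,3S). The E alkene comes from acid equilibration of the enal.
5. Helpers and their removal: F on C7a (leaves in the key step); CO2Me on C5 (activator, later reduced and reoxidised to CHO); carboxylate on the C3 carbon (silent stand-in for CH2OH, later reduced); MOM on the ring B phenol (cleaved in the last step).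

Key step: step 8

Remark: benzofuran numbering (O1, C2, C3, C3a, C4–C7, C7a) is used throughout; ring A is the benzo ring and ring B the 4-hydroxy-3-methoxyphenyl group. Compounds 1, 5 and 8 are taken as the commercial starting materials.

**Route**

Step 1
Reactants: 1 methyl 4-fluoro-3-methoxybenzoate
Product: 2 methyl 4-fluoro-3-methoxy-5-(4,4,5,5-tetramethyl-1,3,2-dioxaborolan-2-yl)benzoate
Conditions: B2pin2 (1.0 equiv), [Ir(OMe)(cod)]2 (cat.), 4,4′-di-tert-butyl-2,2′-bipyridine (cat.), THF, 80 °C
Reagents that add atoms: bis(pinacolato)diboron, CC1(C)OB(OC1(C)C)B2OC(C)(C)C(C)(C)O2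
Why: Iridium-catalysed aromatic C–H borylation is sterically governed and should occur at the C–H ortho to fluorine (C5 of the benzoate, the future C3a), because the other two ring hydrogens lie between CO2Me and OMe or ortho to CO2Me, and a C–H next to fluorine is also electronically favoured.

Step 2
Reactants: 2 methyl 4-fluoro-3-methoxy-5-(4,4,5,5-tetramethyl-1,3,2-dioxaborolan-2-yl)benzoate
Product: 3 methyl 3-(2-tert-butoxy-2-oxoethyl)-4-fluoro-5-methoxybenzoate
Conditions: BrCH2CO2t-Bu, Pd(OAc)2 (cat.), P(o-tol)3 (cat.), K3PO4, THF/H2O, 40 °C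
Reagents that add atoms: tert-butyl bromoacetate, CC(C)(C)OC(=O)CBr
Why: Suzuki–Miyaura-type sp2–sp3 coupling of an arylboronate with an α-bromo ester (oxidative addition of the C–Br bond to zerovalent palladium, transmetalation, reductive elimination) is an established entry to arylacetic esters, and the mild phosphate base should leave both esters and the aryl fluoride untouched.

Step 3
Reactants: 3 methyl 3-(2-tert-butoxy-2-oxoethyl)-4-fluoro-5-methoxybenzoate
Product: 4 2-[2-fluoro-3-methoxy-5-(methoxycarbonyl)phenyl]acetic acid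
Conditions: CF3CO2H, CH2Cl2, rt
Reagents that add atoms: none
Why: Acidolysis of the tert-butyl ester through the tert-butyl cation (lost as isobutene) should free the acetic acid, while the methyl benzoate cannot ionise and survives.

Step 4
Reactants: 4 2-[2-fluoro-3-methoxy-5-(methoxycarbonyl)phenyl]acetic acid; 5 (R)-4-benzyloxazolidin-2-one
Product: 7 methyl 3-{2-[(4R)-4-benzyl-2-oxooxazolidin-3-yl]-2-oxoethyl}-4-fluoro-5-methoxybenzoate, via mixed pivalic anhydride 6 (not isolated)
Conditions: t-BuCOCl, Et3N, THF, −20 °C; then 5, LiCl, −20 °C to rt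
Reagents that add atoms: pivaloyl chloride, CC(C)(C)C(=O)Cl (its atoms are held only by intermediate 6)
Why: N-acylation of the oxazolidinone through the mixed pivalic anhydride under LiCl/Et3N activation is the standard way to load an arylacetic acid onto the auxiliary, attack occurring at the less hindered arylacetyl carbonyl.

Step 5
Reactants: 8 vanillin (4-hydroxy-3-methoxybenzaldehyde)
Product: 9 3-methoxy-4-(methoxymethoxy)benzaldehyde
Conditions: MeOCH2Cl, i-Pr2NEt, CH2Cl2, 0 °C to rt
Reagents that add atoms: chloromethyl methyl ether, COCCl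
Why: Williamson-type O-alkylation of the phenol with the reactive α-chloro ether masks it as an acetal that is stable to base, hydride and MnO2 and is removed by the final acid treatment.

Step 6
Reactants: 7 methyl 3-{2-[(4R)-4-benzyl-2-oxooxazolidin-3-yl]-2-oxoethyl}-4-fluoro-5-methoxybenzoate; 9 3-methoxy-4-(methoxymethoxy)benzaldehyde
Product: 12 (4R)-4-benzyl-3-{(2R,3R)-2-[2-fluoro-3-methoxy-5-(methoxycarbonyl)phenyl]-3-hydroxy-3-[3-methoxy-4-(methoxymethoxy)phenyl]propanoyl}oxazolidin-2-one, via Z dibutylboron enolate 10 (not isolated), via dibutylboron aldolate 11 (not isolated)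
Conditions: n-Bu2BOTf, i-Pr2NEt, CH2Cl2, −78 to 0 °C; 9, −78 to 0 °C; then pH 7 buffer, MeOH, 30% H2O2, 0 °C
Reagents that add atoms: dibutylboron triflate, CCCCB(CCCC)OS(=O)(=O)C(F)(F)F (boron and butyl groups are held only by intermediates 10 and 11)
Why: In this Evans syn aldol reaction, soft enolisation gives the Z boron enolate, which should add to the aldehyde through a closed Zimmerman–Traxler chair on the enolate face away from the benzyl group of the (R)-auxiliary, setting the future C3 and C2 together as the (2R,3R) syn adduct (propanoyl numbering).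

Step 7
Reactants: 12 (4R)-4-benzyl-3-{(2R,3R)-2-[2-fluoro-3-methoxy-5-(methoxycarbonyl)phenyl]-3-hydroxy-3-[3-methoxy-4-(methoxymethoxy)phenyl]propanoyl}oxazolidin-2-one
Product: 14 (2R,3R)-2-[2-fluoro-3-methoxy-5-(methoxycarbonyl)phenyl]-3-hydroxy-3-[3-methoxy-4-(methoxymethoxy)phenyl]propanoic acid, via peroxy acid 13 (not isolated)
Conditions: LiOH, 30% H2O2, THF/H2O, 0 °C; then aq. Na2SO3; then 1 M HCl to pH 3
Reagents that add atoms: hydrogen peroxide, OO
Why: Hydroperoxide cleavage of the N-acyloxazolidinone is selective for the exocyclic imide carbonyl over the methyl benzoate and, at 0 °C, should release the acid (after sulfite reduction of the peroxy acid) without retro-aldol cleavage or epimerisation of the α-aryl centre.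

Step 8
Reactants: 14 (2R,3R)-2-[2-fluoro-3-methoxy-5-(methoxycarbonyl)phenyl]-3-hydroxy-3-[3-methoxy-4-(methoxymethoxy)phenyl]propanoic acid
Product: 16 (2R,3R)-7-methoxy-5-(methoxycarbonyl)-2-[3-methoxy-4-(methoxymethoxy)phenyl]-2,3-dihydro-1-benzofuran-3-carboxylic acid (2,3-trans), via dipotassium alkoxide carboxylate 15 (not isolated)
Conditions: KHMDS (2.2 equiv), THF/DMF, −20 °C to rt; then 1 M HCl to pH 3
Reagents that add atoms: potassium bis(trimethylsilyl)amide, C[Si](C)(C)[N-][Si](C)(C)C.[K+] (potassium is held only by intermediate 15)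
Why: Double deprotonation gives the dianion, whose C2 alkoxide adds to C7a of ring A to form a Meisenheimer adduct with the charge delocalised onto the CO2Me group at C5 (para to C7a), and loss of fluoride then rearomatises ring A and forges O1–C7a (addition–elimination SNAr). The closest known reaction type is the intramolecular SNAr etherification of 2-(2-fluoroaryl)ethanols that carry a para carbonyl group, which gives 2,3-dihydrobenzofurans. The dihydrofuran ring closes in a 5-exo-trig mode, the oxygen attacking the arene carbon that completes the ring O1–C2–C3–C3a–C7a. No stereocentre is created: the C2–O and C3–H bonds are untouched, so the syn aldol configuration is carried over with retention and appears as the 2,3-trans ring with ring B and the C3 carboxylate on opposite faces. The step needs a choice between two oxygens that could each close a five-membered ring and suppression of retro-aldol cleavage; holding the C3 carbon at the carboxylate level secures both, because a carboxylate is a far weaker SNAr nucleophile than an alkoxide and a retro-aldol would have to expel an enediolate dianion. Site selectivity follows from the single fluoride on C7a, the only ring A position that is both para to the ester and within reach of the alkoxide.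

Step 9
Reactants: 16 (2R,3R)-7-methoxy-5-(methoxycarbonyl)-2-[3-methoxy-4-(methoxymethoxy)phenyl]-2,3-dihydro-1-benzofuran-3-carboxylic acid
Product: 17 {(2R,3S)-3-(hydroxymethyl)-7-methoxy-2-[3-methoxy-4-(methoxymethoxy)phenyl]-2,3-dihydro-1-benzofuran-5-yl}methanol
Conditions: LiAlH4, THF, 0 to 50 °C; then H2O, 15% aq. NaOH
Reagents that add atoms: none
Why: Hydride reduction with LiAlH4 should take the carboxylic acid (through its aluminium carboxylate) and the methyl ester to the two primary alcohols without touching the aryl ethers, the MOM acetal or either stereocentre.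

Step 10
Reactants: 17 {(2R,3S)-3-(hydroxymethyl)-7-methoxy-2-[3-methoxy-4-(methoxymethoxy)phenyl]-2,3-dihydro-1-benzofuran-5-yl}methanol
Product: 18 (2R,3S)-3-(hydroxymethyl)-7-methoxy-2-[3-methoxy-4-(methoxymethoxy)phenyl]-2,3-dihydro-1-benzofuran-5-carbaldehyde
Conditions: activated MnO2, CH2Cl2, rt
Reagents that add atoms: none
Why: Manganese dioxide oxidises only benzylic and allylic alcohols, so the electron-rich ring A benzylic alcohol should go to the aldehyde while the saturated primary alcohol on C3 stays.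

Step 11
Reactants: 18 (2R,3S)-3-(hydroxymethyl)-7-methoxy-2-[3-methoxy-4-(methoxymethoxy)phenyl]-2,3-dihydro-1-benzofuran-5-carbaldehyde
Product: 21 balanophonin, via vinyl dioxolane 19 (not isolated), via MOM-protected balanophonin 20 (not isolated)
Conditions: (1,3-dioxolan-2-ylmethyl)triphenylphosphonium bromide, LiOMe, DMF, 80 °C; then 3 M HCl, THF, rt to 40 °C
Reagents that add atoms: (1,3-dioxolan-2-ylmethyl)triphenylphosphonium bromide, [Br-].C(C1OCCO1)[P+](c1ccccc1)(c1ccccc1)c1ccccc1; water, O
Why: Wittig olefination with the acetal-masked formylmethylene ylide adds the two-carbon unit, and aqueous acid should then hydrolyse the dioxolane, equilibrate the enal to the E isomer and cleave the aryl MOM acetal, any reversible ionisation at C2 returning the more stable trans ring because C3 stays fixed.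

**Compound list**

1 | methyl 4-fluoro-3-methoxybenzoate | COC(=O)c1ccc(F)c(OC)c1 | starting material
2 | methyl 4-fluoro-3-methoxy-5-(4,4,5,5-tetramethyl-1,3,2-dioxaborolan-2-yl)benzoate | COC(=O)c1cc(OC)c(F)c(c1)B2OC(C)(C)C(C)(C)O2 | intermediate
3 | methyl 3-(2-tert-butoxy-2-oxoethyl)-4-fluoro-5-methoxybenzoate | COC(=O)c1cc(CC(=O)OC(C)(C)C)c(F)c(OC)c1 | intermediate
4 | 2-[2-fluoro-3-methoxy-5-(methoxycarbonyl)phenyl]acetic acid | COC(=O)c1cc(CC(=O)O)c(F)c(OC)c1 | intermediate
5 | (R)-4-benzyloxazolidin-2-one | O=C1N[C@H](Cc2ccccc2)CO1 | starting material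
6 | 2-[2-fluoro-3-methoxy-5-(methoxycarbonyl)phenyl]acetic pivalic anhydride (not isolated) | COC(=O)c1cc(CC(=O)OC(=O)C(C)(C)C)c(F)c(OC)c1 | intermediate
7 | methyl 3-{2-[(4R)-4-benzyl-2-oxooxazolidin-3-yl]-2-oxoethyl}-4-fluoro-5-methoxybenzoate | COC(=O)c1cc(CC(=O)N2[C@H](Cc3ccccc3)COC2=O)c(F)c(OC)c1 | intermediate
8 | vanillin (4-hydroxy-3-methoxybenzaldehyde) | COc1cc(C=O)ccc1O | starting material
9 | 3-methoxy-4-(methoxymethoxy)benzaldehyde | COCOc1ccc(C=O)cc1OC | intermediate
10 | Z dibutylboron enolate of 7 (not isolated) | CCCCB(CCCC)O/C(=C\c1cc(C(=O)OC)cc(OC)c1F)N1[C@H](Cc2ccccc2)COC1=O | intermediate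
11 | dibutylboron aldolate, the O-dibutylboryl derivative of 12 (not isolated) | CCCCB(CCCC)O[C@H]([C@H](C(=O)N1[C@H](Cc2ccccc2)COC1=O)c1cc(C(=O)OC)cc(OC)c1F)c1ccc(OCOC)c(OC)c1 | intermediate
12 | (4R)-4-benzyl-3-{(2R,3R)-2-[2-fluoro-3-methoxy-5-(methoxycarbonyl)phenyl]-3-hydroxy-3-[3-methoxy-4-(methoxymethoxy)phenyl]propanoyl}oxazolidin-2-one (syn aldol adduct) | O=C([C@H](c1cc(C(=O)OC)cc(OC)c1F)[C@@H](O)c1ccc(OCOC)c(OC)c1)N1[C@H](Cc2ccccc2)COC1=O | intermediate
13 | (2R,3R)-2-[2-fluoro-3-methoxy-5-(methoxycarbonyl)phenyl]-3-hydroxy-3-[3-methoxy-4-(methoxymethoxy)phenyl]propaneperoxoic acid (not isolated) | OOC(=O)[C@H](c1cc(C(=O)OC)cc(OC)c1F)[C@@H](O)c1ccc(OCOC)c(OC)c1 | intermediate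
14 | (2R,3R)-2-[2-fluoro-3-methoxy-5-(methoxycarbonyl)phenyl]-3-hydroxy-3-[3-methoxy-4-(methoxymethoxy)phenyl]propanoic acid | OC(=O)[C@H](c1cc(C(=O)OC)cc(OC)c1F)[C@@H](O)c1ccc(OCOC)c(OC)c1 | intermediate
15 | dipotassium alkoxide carboxylate of 14 (not isolated) | [K+].[K+].[O-]C(=O)[C@H](c1cc(C(=O)OC)cc(OC)c1F)[C@@H]([O-])c1ccc(OCOC)c(OC)c1 | intermediate
16 | (2R,3R)-7-methoxy-5-(methoxycarbonyl)-2-[3-methoxy-4-(methoxymethoxy)phenyl]-2,3-dihydro-1-benzofuran-3-carboxylic acid (2,3-trans) | OC(=O)[C@@H]1c2cc(C(=O)OC)cc(OC)c2O[C@H]1c1ccc(OCOC)c(OC)c1 | intermediate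
17 | {(2R,3S)-3-(hydroxymethyl)-7-methoxy-2-[3-methoxy-4-(methoxymethoxy)phenyl]-2,3-dihydro-1-benzofuran-5-yl}methanol | OC[C@@H]1c2cc(CO)cc(OC)c2O[C@H]1c1ccc(OCOC)c(OC)c1 | intermediate
18 | (2R,3S)-3-(hydroxymethyl)-7-methoxy-2-[3-methoxy-4-(methoxymethoxy)phenyl]-2,3-dihydro-1-benzofuran-5-carbaldehyde | OC[C@@H]1c2cc(C=O)cc(OC)c2O[C@H]1c1ccc(OCOC)c(OC)c1 | intermediate
19 | {(2R,3S)-5-[2-(1,3-dioxolan-2-yl)ethenyl]-7-methoxy-2-[3-methoxy-4-(methoxymethoxy)phenyl]-2,3-dihydro-1-benzofuran-3-yl}methanol (E/Z mixture, not isolated) | OC[C@@H]1c2cc(C=CC3OCCO3)cc(OC)c2O[C@H]1c1ccc(OCOC)c(OC)c1 | intermediate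
20 | (E)-3-{(2R,3S)-3-(hydroxymethyl)-7-methoxy-2-[3-methoxy-4-(methoxymethoxy)phenyl]-2,3-dihydro-1-benzofuran-5-yl}prop-2-enal (not isolated) | OC[C@@H]1c2cc(/C=C/C=O)cc(OC)c2O[C@H]1c1ccc(OCOC)c(OC)c1 | intermediate
21 | balanophonin, (E)-3-[(2R,3S)-2-(4-hydroxy-3-methoxyphenyl)-3-(hydroxymethyl)-7-methoxy-2,3-dihydro-1-benzofuran-5-yl]prop-2-enal | COc1cc([C@@H]2Oc3c(OC)cc(/C=C/C=O)cc3[C@H]2CO)ccc1O | target

**Step count and risks**

Total step count: 11. Longest linear sequence: 10 steps (steps 1–4 and 6–11; step 5 is a one-step side branch).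

The three steps most likely to fail:

Step 2. What may go wrong: protodeboronation of the ortho-fluorinated arylboronate and homocoupling may outrun transmetalation to the palladium enolate. The fallback inverts the polarity of the coupling and sets out from 2. Copper-mediated bromodeboronation (CuBr2, MeOH/H2O, 80 °C) should give methyl 3-bromo-4-fluoro-5-methoxybenzoate F1. A Negishi-type α-arylation of the commercial Reformatsky-type reagent (2-tert-butoxy-2-oxoethyl)zinc chloride (Pd(dba)2, XPhos, THF, 50 °C) then comes back to the route at 3.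

Step 8. What may go wrong: retro-aldol fragmentation of the benzylic alkoxide, or slow closure of a poorly soluble dianion with competing cleavage of the methyl ester. The fallback replaces the carboxylate stand-in by an ether and sets out from 12. Reductive removal of the auxiliary (LiBH4, THF/MeOH, 0 °C) should give methyl 3-{(1R,2S)-1,3-dihydroxy-1-[3-methoxy-4-(methoxymethoxy)phenyl]propan-2-yl}-4-fluoro-5-methoxybenzoate F2. Selective tritylation of the primary hydroxyl (TrCl, Et3N, DMAP, CH2Cl2) should give the trityl ether F3. The same SNAr closure at O1–C7a (KHMDS, 1.1 equiv, THF/DMF) should give the cyclised trityl ether ester F4, whose alkoxide has no retro-aldol exit. Detritylation (80% aq. AcOH, 40 °C) should give the hydroxy ester F5, and LiAlH4 reduction of F5 comes back to the route at 17.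

Step 11. What may go wrong: incomplete cleavage of the MOM acetal, acid-induced ionisation at C2 during the one-pot unmasking, or poor E/Z control. The fallback builds the enal by oxidation-level adjustment without protic acid and sets out from 18. A Horner–Wadsworth–Emmons reaction with triethyl phosphonoacetate (NaH, THF, 0 °C to rt) should give the ethyl E cinnamate F6. Reduction with i-Bu2AlH (CH2Cl2, −78 °C) should give the allylic alcohol F7. MnO2 (CH2Cl2, rt) should oxidise only the allylic alcohol to 20. The MOM group is then removed under non-protic conditions (Me3SiOTf, 2,2′-bipyridyl, CH2Cl2, 0 °C; then H2O), which comes back to the route at 21.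

Further compounds
F1 | step 2 | methyl 3-bromo-4-fluoro-5-methoxybenzoate | COC(=O)c1cc(Br)c(F)c(OC)c1
F2 | step 8 | methyl 3-{(1R,2S)-1,3-dihydroxy-1-[3-methoxy-4-(methoxymethoxy)phenyl]propan-2-yl}-4-fluoro-5-methoxybenzoate | OC[C@H](c1cc(C(=O)OC)cc(OC)c1F)[C@@H](O)c1ccc(OCOC)c(OC)c1
F3 | step 8 | methyl 4-fluoro-3-{(1R,2S)-1-hydroxy-1-[3-methoxy-4-(methoxymethoxy)phenyl]-3-(trityloxy)propan-2-yl}-5-methoxybenzoate | c1ccccc1C(c1ccccc1)(c1ccccc1)OC[C@H](c1cc(C(=O)OC)cc(OC)c1F)[C@@H](O)c1ccc(OCOC)c(OC)c1
F4 | step 8 | methyl (2R,3S)-7-methoxy-2-[3-methoxy-4-(methoxymethoxy)phenyl]-3-(trityloxymethyl)-2,3-dihydro-1-benzofuran-5-carboxylate | c1ccccc1C(c1ccccc1)(c1ccccc1)OC[C@@H]1c2cc(C(=O)OC)cc(OC)c2O[C@H]1c1ccc(OCOC)c(OC)c1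
F5 | step 8 | methyl (2R,3S)-3-(hydroxymethyl)-7-methoxy-2-[3-methoxy-4-(methoxymethoxy)phenyl]-2,3-dihydro-1-benzofuran-5-carboxylate | OC[C@@H]1c2cc(C(=O)OC)cc(OC)c2O[C@H]1c1ccc(OCOC)c(OC)c1
F6 | step 11 | ethyl (E)-3-{(2R,3S)-3-(hydroxymethyl)-7-methoxy-2-[3-methoxy-4-(methoxymethoxy)phenyl]-2,3-dihydro-1-benzofuran-5-yl}prop-2-enoate | OC[C@@H]1c2cc(/C=C/C(=O)OCC)cc(OC)c2O[C@H]1c1ccc(OCOC)c(OC)c1
F7 | step 11 | (E)-3-{(2R,3S)-3-(hydroxymethyl)-7-methoxy-2-[3-methoxy-4-(methoxymethoxy)phenyl]-2,3-dihydro-1-benzofuran-5-yl}prop-2-en-1-ol | OC[C@@H]1c2cc(/C=C/CO)cc(OC)c2O[C@H]1c1ccc(OCOC)c(OC)c1
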